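## Retrosynthetic overview

1. The target comes from a bicyclic α-methylene lactone carbinol by 1,4-reduction, which sets the lactone methyl centre, and oxidation of the side-chain carbinol.
2. Both rings form together in the only ring-forming step. An acyclic bromo acetal is unmasked, then closed by intramolecular indium allylation (C5–C6 bond) and lactonisation (O6–C9 bond).
3. The acyclic precursor comes from a trisubstituted 2,3-epoxy alcohol, opened at C7 with inversion by isobutyric acid. This gives the tertiary C1–OH and the C7 ester.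
4. The epoxy alcohol comes from asymmetric epoxidation of an (E)-α-branched enal followed by propenyl addition. The enal comes from an aldol condensation with glyoxal monoacetal.
5. The chain and the C2 methyl centre come from (S)-citronellal, extended by cross-metathesis with methyl 2-(hydroxymethyl)acrylate.

**Atom labels:** C1 = carbinol carbon bearing the side chain, C2 = CHMe, C3 and C4 = CH2, C5 and C6 = ring-fusion carbons (C6 bears the lactone O), C7 = CH–O-isobutyrate, C8 = lactone α-carbon, C9 = lactone C=O, C10 = first side-chain carbon.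

**Assumption:** the C10 carbinol centre made in step 4 is carried as an epimer mixture and drawn without configuration, because step 9 destroys it.

## Forward route

Step 1
Reactants: 1 (S)-citronellal; 2 methyl 2-(hydroxymethyl)acrylate
Product: 3 methyl (2E,6S)-2-(hydroxymethyl)-6-methyl-8-oxooct-2-enoate
Conditions: 2 (3 equiv), second-generation Hoveyda–Grubbs catalyst (2 mol %), dimethyl carbonate, 80 °C, Ar sweep
Reagents that add atoms: none
Why: Olefin cross-metathesis of the prenyl end with a 1,1-disubstituted acrylate behaves like the known citronellal/methacrylate case, is driven by loss of isobutene, gives the alkene with the chain trans to the ester, and leaves C2 (S) untouched.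

Step 2
Reactants: 3 methyl (2E,6S)-2-(hydroxymethyl)-6-methyl-8-oxooct-2-enoate; 4 2,2-dimethoxyacetaldehyde
Product: 5 methyl (2E,6S,7E)-7-formyl-2-(hydroxymethyl)-9,9-dimethoxy-6-methylnona-2,7-dienoate
Conditions: 4 (60 % aq, 2 equiv), pyrrolidine (20 mol %), propanoic acid (20 mol %), iPrOH, 45 °C
Reagents that add atoms: none
Why: Amine-catalysed crossed aldol condensation onto a non-enolisable acceptor (the reaction type used to make 2-methylfumaraldehyde monoacetal) gives the thermodynamic (E)-enal, with C6 trans to the formyl group as the epoxide route requires.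

Step 3
Reactants: 5 methyl (2E,6S,7E)-7-formyl-2-(hydroxymethyl)-9,9-dimethoxy-6-methylnona-2,7-dienoate
Product: 6 methyl (2E,6S)-6-[(2S,3S)-3-(dimethoxymethyl)-2-formyloxiran-2-yl]-2-(hydroxymethyl)hept-2-enoate
Conditions: 50 % aq H2O2 (1.5 equiv), 9-amino(9-deoxy)epi-cinchona amine·TRIP phosphate salt (10 mol %, pseudoenantiomer giving Si-face attack), THF, 45 °C
Reagents that add atoms: hydrogen peroxide OO
Why: Iminium-catalysed asymmetric Weitz–Scheffer epoxidation of an α-branched enal touches only the enal alkene (the tail enoate is inert), and the chiral ion pair directs peroxide to the Si face of C7 so that C1 and C7 are set together stereospecifically.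

Step 4
Reactants: 6 methyl (2E,6S)-6-[(2S,3S)-3-(dimethoxymethyl)-2-formyloxiran-2-yl]-2-(hydroxymethyl)hept-2-enoate; 7 propyne
Product: 8 methyl (2E,6S)-6-{(2R,3S)-3-(dimethoxymethyl)-2-[(2E)-1-hydroxybut-2-en-1-yl]oxiran-2-yl}-2-(hydroxymethyl)hept-2-enoate (carbinol epimers)
Conditions: 7, Cp2Zr(H)Cl, CH2Cl2, rt; Me2Zn (2.5 equiv), −65 °C; 6, 0 °C; aq NH4Cl
Reagents that add atoms: none
Why: Syn hydrozirconation, zinc transmetalation and 1,2-addition of the alkenylzinc fix the (E)-propenyl geometry and attack only the aldehyde, sparing epoxide, ester and acetal, while the new carbinol centre does not matter.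

Step 5
Reactants: 8 methyl (2E,6S)-6-{(2R,3S)-3-(dimethoxymethyl)-2-[(2E)-1-hydroxybut-2-en-1-yl]oxiran-2-yl}-2-(hydroxymethyl)hept-2-enoate; 9 isobutyric acid
Product: 10 methyl (2E,6S,7R,9E)-7-[(1R)-2,2-dimethoxy-1-(2-methylpropanoyloxy)ethyl]-7,8-dihydroxy-2-(hydroxymethyl)-6-methylundeca-2,9-dienoate (C8 epimers)
Conditions: 9 (3 equiv), Ti(OiPr)4 (1.5 equiv), CH2Cl2, rt; aq tartaric acid
Reagents that add atoms: none
Why: Titanium-assisted opening of a 2,3-epoxy alcohol by a carboxylic acid goes by SN2 at the distal epoxide carbon, so C7 is inverted and acylated in one step while the C1–O bond, and hence the tertiary carbinol configuration, is retained.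

Step 6
Reactants: 10 methyl (2E,6S,7R,9E)-7-[(1R)-2,2-dimethoxy-1-(2-methylpropanoyloxy)ethyl]-7,8-dihydroxy-2-(hydroxymethyl)-6-methylundeca-2,9-dienoate
Product: 11 methyl (2Z,6S,7R,9E)-2-(bromomethyl)-7-[(1R)-2,2-dimethoxy-1-(2-methylpropanoyloxy)ethyl]-7,8-dihydroxy-6-methylundeca-2,9-dienoate
Conditions: NBS, Me2S, CH2Cl2, −30 to 0 °C
Reagents that add atoms: N-bromosuccinimide O=C1CCC(=O)N1Br
Why: Corey–Kim-type bromination through the alkoxysulfonium salt picks the unhindered primary allylic alcohol over the neopentyl-like secondary carbinol and the tertiary alcohol and creates no stereocentre.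

Step 7
Reactants: 11 methyl (2Z,6S,7R,9E)-2-(bromomethyl)-7-[(1R)-2,2-dimethoxy-1-(2-methylpropanoyloxy)ethyl]-7,8-dihydroxy-6-methylundeca-2,9-dienoate
Product: 14 (3aS,6S,7R,8S,8aR)-7-hydroxy-7-[(2E)-1-hydroxybut-2-en-1-yl]-6-methyl-3-methylidene-2-oxooctahydro-2H-cyclohepta[b]furan-8-yl 2-methylpropanoate, via bromo aldehyde 12 (not isolated), via ring-closed hydroxy ester 13 (not isolated)
Conditions: 0.5 M aq HCl/THF 1:3, rt; then dilute to 0.005 M, indium powder (3 equiv), sonication, rt to 40 °C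
Reagents that add atoms: water O
Why: After acetal hydrolysis, indium converts the allylic bromide into a water-tolerant allylindium that adds through C5 to the C6 aldehyde (released from its lactol) in an intramolecular Barbier allylation, and the cis γ-hydroxy ester lactonises at once (Dreiding–Schmidt-type annulation), so cycloheptane and lactone arise together on the unprotected substrate; the closed chair with the C4 chain cis to CH2In gives the syn adduct (cis fusion, C5 S), and the forming seven-membered chair that keeps C2-Me, the C1 side chain and the acrylate equatorial with the C6=O and C7–O dipoles anti places O6 trans to the isobutyrate (C6 R).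

Step 8
Reactants: 14 (3aS,6S,7R,8S,8aR)-7-hydroxy-7-[(2E)-1-hydroxybut-2-en-1-yl]-6-methyl-3-methylidene-2-oxooctahydro-2H-cyclohepta[b]furan-8-yl 2-methylpropanoate
Product: 15 (3R,3aS,6S,7R,8S,8aR)-7-hydroxy-7-[(2E)-1-hydroxybut-2-en-1-yl]-3,6-dimethyl-2-oxooctahydro-2H-cyclohepta[b]furan-8-yl 2-methylpropanoate
Conditions: NaBH4, MeOH, −20 to 0 °C
Reagents that add atoms: none
Why: Conjugate hydride reduction of the α-methylene lactone leaves the isolated propenyl alkene and the esters alone, and kinetic protonation of the lactone enolate from the convex face (the face of H-3a and H-8a) puts the methyl group on the concave face (C8 R).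

Step 9
Reactants: 15 (3R,3aS,6S,7R,8S,8aR)-7-hydroxy-7-[(2E)-1-hydroxybut-2-en-1-yl]-3,6-dimethyl-2-oxooctahydro-2H-cyclohepta[b]furan-8-yl 2-methylpropanoate
Product: 16 (3R,3aS,6S,7S,8S,8aR)-7-[(2E)-but-2-enoyl]-7-hydroxy-3,6-dimethyl-2-oxooctahydro-2H-cyclohepta[b]furan-8-yl 2-methylpropanoate (target)
Conditions: 2-iodoxybenzoic acid (1.5 equiv), DMSO, rt
Reagents that add atoms: none
Why: Oxidation with 2-iodoxybenzoic acid converts the secondary allylic alcohol of the secondary/tertiary 1,2-diol into the α-hydroxy enone without glycol cleavage, merges both carbinol epimers and touches no other stereocentre.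

## Compound list

1 | (S)-citronellal, (3S)-3,7-dimethyloct-6-enal | C[C@@H](CCC=C(C)C)CC=O | starting material
2 | methyl 2-(hydroxymethyl)acrylate | C=C(CO)C(=O)OC | starting material
3 | methyl (2E,6S)-2-(hydroxymethyl)-6-methyl-8-oxooct-2-enoate | O=CC[C@@H](C)CC/C=C(\CO)C(=O)OC | intermediate
4 | 2,2-dimethoxyacetaldehyde | COC(OC)C=O | starting material
5 | methyl (2E,6S,7E)-7-formyl-2-(hydroxymethyl)-9,9-dimethoxy-6-methylnona-2,7-dienoate | O=C/C(=C/C(OC)OC)[C@@H](C)CC/C=C(\CO)C(=O)OC | intermediate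
6 | methyl (2E,6S)-6-[(2S,3S)-3-(dimethoxymethyl)-2-formyloxiran-2-yl]-2-(hydroxymethyl)hept-2-enoate | O=C[C@]1(O[C@@H]1C(OC)OC)[C@@H](C)CC/C=C(\CO)C(=O)OC | intermediate
7 | propyne | CC#C | starting material
8 | methyl (2E,6S)-6-{(2R,3S)-3-(dimethoxymethyl)-2-[(2E)-1-hydroxybut-2-en-1-yl]oxiran-2-yl}-2-(hydroxymethyl)hept-2-enoate (carbinol epimers) | C/C=C/C(O)[C@]1(O[C@@H]1C(OC)OC)[C@@H](C)CC/C=C(\CO)C(=O)OC | intermediate
9 | isobutyric acid | CC(C)C(=O)O | starting material
10 | methyl (2E,6S,7R,9E)-7-[(1R)-2,2-dimethoxy-1-(2-methylpropanoyloxy)ethyl]-7,8-dihydroxy-2-(hydroxymethyl)-6-methylundeca-2,9-dienoate (C8 epimers) | C/C=C/C(O)[C@@](O)([C@@H](OC(=O)C(C)C)C(OC)OC)[C@@H](C)CC/C=C(\CO)C(=O)OC | intermediate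
11 | methyl (2Z,6S,7R,9E)-2-(bromomethyl)-7-[(1R)-2,2-dimethoxy-1-(2-methylpropanoyloxy)ethyl]-7,8-dihydroxy-6-methylundeca-2,9-dienoate | C/C=C/C(O)[C@@](O)([C@@H](OC(=O)C(C)C)C(OC)OC)[C@@H](C)CC/C=C(\CBr)C(=O)OC | intermediate
12 | methyl (2Z,6S,7R,9E)-2-(bromomethyl)-7,8-dihydroxy-6-methyl-7-[(1R)-1-(2-methylpropanoyloxy)-2-oxoethyl]undeca-2,9-dienoate (open form of its five-membered lactol) | C/C=C/C(O)[C@@](O)([C@@H](OC(=O)C(C)C)C=O)[C@@H](C)CC/C=C(\CBr)C(=O)OC | intermediate
13 | methyl 2-{(1S,2R,3S,4R,5S)-2,4-dihydroxy-4-[(2E)-1-hydroxybut-2-en-1-yl]-5-methyl-3-(2-methylpropanoyloxy)cycloheptyl}prop-2-enoate | C/C=C/C(O)[C@]1(O)[C@@H](C)CC[C@@H](C(=C)C(=O)OC)[C@@H](O)[C@@H]1OC(=O)C(C)C | intermediate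
14 | (3aS,6S,7R,8S,8aR)-7-hydroxy-7-[(2E)-1-hydroxybut-2-en-1-yl]-6-methyl-3-methylidene-2-oxooctahydro-2H-cyclohepta[b]furan-8-yl 2-methylpropanoate | C/C=C/C(O)[C@]1(O)[C@@H](C)CC[C@@H]2[C@@H](OC(=O)C2=C)[C@@H]1OC(=O)C(C)C | intermediate
15 | (3R,3aS,6S,7R,8S,8aR)-7-hydroxy-7-[(2E)-1-hydroxybut-2-en-1-yl]-3,6-dimethyl-2-oxooctahydro-2H-cyclohepta[b]furan-8-yl 2-methylpropanoate | C/C=C/C(O)[C@]1(O)[C@@H](C)CC[C@@H]2[C@@H](OC(=O)[C@@H]2C)[C@@H]1OC(=O)C(C)C | intermediate
16 | (3R,3aS,6S,7S,8S,8aR)-7-[(2E)-but-2-enoyl]-7-hydroxy-3,6-dimethyl-2-oxooctahydro-2H-cyclohepta[b]furan-8-yl 2-methylpropanoate | C/C=C/C(=O)[C@]1(O)[C@@H](C)CC[C@@H]2[C@@H](OC(=O)[C@@H]2C)[C@@H]1OC(=O)C(C)C | target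

## Step count and risks

Total step count: 9. Longest linear sequence: 9 (from 1).

**Most likely to fail, first: step 7.** A seven-membered closure in water competes with protonolysis of the allylindium and with oligomerisation. The labile allylmetal may also erode the C5/C6 selectivity.

The fallback replaces the in-situ Barbier species by an isolated, configurationally defined allylboron reagent. It sets out from 11 and comes back at 14.
- Borylation with B2pin2 and Pd2(dba)3 gives the primary allylboronate acetal F1.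
- Aqueous trifluoroacetic acid unmasks it to the boronate aldehyde F2.
- In dilute toluene at 80 °C with Sc(OTf)3 (10 mol %), F2 closes through the closed-chair intramolecular allylboration. The borate lactonises on work-up to 14.

**Second: step 3.** The bulky secondary alkyl group on the enal α-carbon may slow iminium formation or lower the facial selectivity.

The fallback moves stereocontrol to a reagent-controlled epoxidation of an allylic alcohol in the prenyl series. It sets out from 1 (with 4) and comes back at 6.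
- The same aldol condensation gives the prenyl enal F3.
- NaBH4/CeCl3·7H2O gives the allylic alcohol F4.
- Sharpless asymmetric epoxidation (Ti(OiPr)4, D-(−)-diisopropyl tartrate, tBuOOH, 4 Å sieves, −20 °C) delivers oxygen from the required face and gives the epoxy alcohol F5.
- Parikh–Doering oxidation gives the epoxy aldehyde F6.
- Cross-metathesis of F6 with 2 gives 6.

**Third: step 5.** Attack at C7 is slowed by the neighbouring acetal. Opening at the tertiary C1, or acyl migration to the C10 hydroxyl, could intervene.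

The fallback makes C7 the only possible electrophilic site by raising C10 to the ketone. It sets out from 8 and comes back at 11.
- Selective bromination with NBS/Me2S gives the bromo epoxy alcohol F7.
- 2-Iodoxybenzoic acid gives the bromo epoxy enone F8. Its acyl-bearing quaternary carbon cannot be attacked.
- Isobutyric acid with its caesium salt at 50 °C then opens F8 at C7 with inversion, giving the bromo hydroxy enone isobutyrate F9.
- Luche reduction (NaBH4, CeCl3·7H2O, MeOH, −78 °C) gives 11.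

## Further compounds

F1 | step 7 | methyl (2E,6S,7R,9E)-7-[(1R)-2,2-dimethoxy-1-(2-methylpropanoyloxy)ethyl]-7,8-dihydroxy-6-methyl-2-[(4,4,5,5-tetramethyl-1,3,2-dioxaborolan-2-yl)methyl]undeca-2,9-dienoate | C/C=C/C(O)[C@@](O)([C@@H](OC(=O)C(C)C)C(OC)OC)[C@@H](C)CC/C=C(\CB1OC(C)(C)C(C)(C)O1)C(=O)OC
F2 | step 7 | methyl (2E,6S,7R,9E)-7,8-dihydroxy-6-methyl-7-[(1R)-1-(2-methylpropanoyloxy)-2-oxoethyl]-2-[(4,4,5,5-tetramethyl-1,3,2-dioxaborolan-2-yl)methyl]undeca-2,9-dienoate | C/C=C/C(O)[C@@](O)([C@@H](OC(=O)C(C)C)C=O)[C@@H](C)CC/C=C(\CB1OC(C)(C)C(C)(C)O1)C(=O)OC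
F3 | step 3 | (2E)-4,4-dimethoxy-2-[(2S)-6-methylhept-5-en-2-yl]but-2-enal | O=C/C(=C/C(OC)OC)[C@@H](C)CCC=C(C)C
F4 | step 3 | (2E)-4,4-dimethoxy-2-[(2S)-6-methylhept-5-en-2-yl]but-2-en-1-ol | OC/C(=C/C(OC)OC)[C@@H](C)CCC=C(C)C
F5 | step 3 | {(2R,3S)-3-(dimethoxymethyl)-2-[(2S)-6-methylhept-5-en-2-yl]oxiran-2-yl}methanol | OC[C@]1(O[C@@H]1C(OC)OC)[C@@H](C)CCC=C(C)C
F6 | step 3 | (2S,3S)-3-(dimethoxymethyl)-2-[(2S)-6-methylhept-5-en-2-yl]oxirane-2-carbaldehyde | O=C[C@]1(O[C@@H]1C(OC)OC)[C@@H](C)CCC=C(C)C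
F7 | step 5 | methyl (2Z,6S)-2-(bromomethyl)-6-{(2R,3S)-3-(dimethoxymethyl)-2-[(2E)-1-hydroxybut-2-en-1-yl]oxiran-2-yl}hept-2-enoate | C/C=C/C(O)[C@]1(O[C@@H]1C(OC)OC)[C@@H](C)CC/C=C(\CBr)C(=O)OC
F8 | step 5 | methyl (2Z,6S)-2-(bromomethyl)-6-{(2S,3S)-2-[(2E)-but-2-enoyl]-3-(dimethoxymethyl)oxiran-2-yl}hept-2-enoate | C/C=C/C(=O)[C@]1(O[C@@H]1C(OC)OC)[C@@H](C)CC/C=C(\CBr)C(=O)OC
F9 | step 5 | methyl (2Z,6S,7S,9E)-2-(bromomethyl)-7-[(1R)-2,2-dimethoxy-1-(2-methylpropanoyloxy)ethyl]-7-hydroxy-6-methyl-8-oxoundeca-2,9-dienoate | C/C=C/C(=O)[C@@](O)([C@@H](OC(=O)C(C)C)C(OC)OC)[C@@H](C)CC/C=C(\CBr)C(=O)OC
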